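Assumption: the SMILES is read as (2S) at the chromene carbon, 2E at the acid alkene (CO2H trans to the C4 methylene, tiglate type) and 6E. The sense of induction of the new catalyst in step 13 cannot be predicted. Of the two pseudo-enantiomeric series, the one that gives (S) is used. The assignment is made by chiral HPLC and ECD.

## Retrosynthetic overview
1. The acid comes from its allyl ester, removed last by neutral Pd(0) deallylation so that C2 is not disturbed.
2. The pyran is the only ring formed (the arene is bought); it closes in the second-to-last step together with C2 (S), by a new catalytic enantioselective tautomerisation/oxa-6π electrocyclisation of a prenylquinone.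
3. The quinone comes from the hydroquinone dimethyl ether (CAN), and the aryl–C1' bond from an arylcopper plus a primary allylic bromide.
4. The (2E)-enoate comes from a Wittig reaction of a C12 hydroxy-aldehyde with an α-homoprenyl stabilised ylide.
5. The hydroxy-aldehyde comes from (E,E)-farnesol by terminal bromohydrin, epoxide and periodate cleavage, so both remaining E-alkenes are bought in.

## Route

Step 1
Reactants: 1 2,3-dimethylhydroquinone
Product: 2 1,4-dimethoxy-2,3-dimethylbenzene
Conditions: MeI, K2CO3, acetone, reflux, N2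
Reagents that add atoms: iodomethane, CI
Why: Williamson ether synthesis, in which both phenoxides are methylated by SN2 and the hydroquinone is masked for the organometallic step.

Step 2
Reactants: 2 1,4-dimethoxy-2,3-dimethylbenzene
Product: 3 1-bromo-2,5-dimethoxy-3,4-dimethylbenzene
Conditions: NBS (1.0 equiv), MeCN, 0 °C to rt, dark
Reagents that add atoms: N-bromosuccinimide, O=C1CCC(=O)N1Br
Why: Electrophilic aromatic bromination, where the two free ring positions are equivalent and one equivalent of NBS stops at the monobromide.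

Step 3
Reactants: 4 (2E,6E)-farnesol
Product: 5 (2E,6E)-farnesyl acetate
Conditions: Ac2O, pyridine, DMAP (cat.), CH2Cl2, 0 °C to rt
Reagents that add atoms: acetic anhydride, CC(=O)OC(C)=O
Why: DMAP-catalysed acylation, and the allylic acetate lowers the nucleophilicity of the 2,3-alkene for step 4.

Step 4
Reactants: 5 (2E,6E)-farnesyl acetate
Product: 6 (2E,6E)-10-bromo-11-hydroxy-3,7,11-trimethyldodeca-2,6-dien-1-yl acetate (racemic)
Conditions: NBS (1.05 equiv), THF/H2O, 0 °C
Reagents that add atoms: N-bromosuccinimide, O=C1CCC(=O)N1Br; water, O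
Why: Terminal-selective bromohydrin formation (van Tamelen conditions) with Markovnikov opening of the bromonium ion by water, and the racemic C10 centre is destroyed in step 6.

Step 5
Reactants: 6 (2E,6E)-10-bromo-11-hydroxy-3,7,11-trimethyldodeca-2,6-dien-1-yl acetate
Product: 8 (2E,6E)-10,11-epoxy-3,7,11-trimethyldodeca-2,6-dien-1-ol (racemic), via epoxy acetate 7 (not isolated)
Conditions: K2CO3, MeOH, rt
Reagents that add atoms: none
Why: Intramolecular Williamson closure of the bromohydrin to the epoxide is followed by carbonate-catalysed transesterification of the acetate.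

Step 6
Reactants: 8 (2E,6E)-10,11-epoxy-3,7,11-trimethyldodeca-2,6-dien-1-ol
Product: 10 (4E,8E)-10-hydroxy-4,8-dimethyldeca-4,8-dienal, via triol 9 (not isolated)
Conditions: H5IO6 (1.1 equiv), THF/Et2O, 0 °C
Reagents that add atoms: none
Why: Acid-catalysed epoxide hydrolysis (water attacks the tertiary carbon) is followed by Malaprade glycol cleavage, which leaves the alkenes and the allylic alcohol untouched.

Step 7
Reactants: 11 5-bromo-2-methylpent-2-ene
Product: 12 5-iodo-2-methylpent-2-ene
Conditions: NaI, acetone, reflux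
Reagents that add atoms: sodium iodide, [Na+].[I-]
Why: Finkelstein halide exchange, driven by precipitation of NaBr, gives the better electrophile for the weakly nucleophilic ylide.

Step 8
Reactants: 12 5-iodo-2-methylpent-2-ene; 13 allyl (triphenyl-λ5-phosphanylidene)acetate
Product: 15 allyl 6-methyl-2-(triphenyl-λ5-phosphanylidene)hept-5-enoate, via phosphonium iodide 14 (not isolated)
Conditions: 12 (1.5 equiv), K2CO3, MeCN, reflux
Reagents that add atoms: none
Why: SN2 C-alkylation of a stabilised ylide, with K2CO3 deprotonating the phosphonium salt so that no ylide is lost to transylidation.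

Step 9
Reactants: 10 (4E,8E)-10-hydroxy-4,8-dimethyldeca-4,8-dienal; 15 allyl 6-methyl-2-(triphenyl-λ5-phosphanylidene)hept-5-enoate
Product: 16 allyl (2E,6E,10E)-12-hydroxy-6,10-dimethyl-2-(4-methylpent-3-en-1-yl)dodeca-2,6,10-trienoate
Conditions: PhMe, 80 °C
Reagents that add atoms: none
Why: Wittig olefination with an α-substituted stabilised ylide places the ester trans to the aldehyde chain (2E), tolerates the free alcohol, and the minor 2Z isomer is removed on silica.

Step 10
Reactants: 16 allyl (2E,6E,10E)-12-hydroxy-6,10-dimethyl-2-(4-methylpent-3-en-1-yl)dodeca-2,6,10-trienoate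
Product: 17 allyl (2E,6E,10E)-12-bromo-6,10-dimethyl-2-(4-methylpent-3-en-1-yl)dodeca-2,6,10-trienoate
Conditions: PBr3 (0.4 equiv), Et2O, −10 °C; used crude
Reagents that add atoms: phosphorus tribromide, BrP(Br)Br
Why: SN2 bromination of a primary allylic alcohol through its phosphite, as is standard for farnesol, proceeds without allylic transposition or loss of E geometry.

Step 11
Reactants: 3 1-bromo-2,5-dimethoxy-3,4-dimethylbenzene; 17 allyl (2E,6E,10E)-12-bromo-6,10-dimethyl-2-(4-methylpent-3-en-1-yl)dodeca-2,6,10-trienoate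
Product: 20 allyl (2E,6E,10E)-12-(2,5-dimethoxy-3,4-dimethylphenyl)-6,10-dimethyl-2-(4-methylpent-3-en-1-yl)dodeca-2,6,10-trienoate, via aryllithium 18 (not isolated), via arylcopper 19 (not isolated)
Conditions: 3 (1.3 equiv), n-BuLi, THF, −78 °C; CuBr·SMe2, −78 to −40 °C; 17, −78 to −20 °C
Reagents that add atoms: none
Why: Bromine–lithium exchange and transmetalation to copper precede an α-selective (SN2) allylic substitution, in which the monoarylcopper attacks only the allylic bromide, leaves both ester functions alone and retains the E-alkene.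

Step 12
Reactants: 20 allyl (2E,6E,10E)-12-(2,5-dimethoxy-3,4-dimethylphenyl)-6,10-dimethyl-2-(4-methylpent-3-en-1-yl)dodeca-2,6,10-trienoate
Product: 21 allyl (2E,6E,10E)-12-(4,5-dimethyl-3,6-dioxocyclohexa-1,4-dien-1-yl)-6,10-dimethyl-2-(4-methylpent-3-en-1-yl)dodeca-2,6,10-trienoate
Conditions: CAN (2.3 equiv), MeCN/H2O, 0 °C, 20 min
Reagents that add atoms: water, O
Why: CAN oxidative demethylation of a hydroquinone dimethyl ether (water adds ipso to the arene radical cation and methanol leaves) is standard on polyprenyl arenes and too fast for the isolated alkenes to react.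

Step 13
Reactants: 21 allyl (2E,6E,10E)-12-(4,5-dimethyl-3,6-dioxocyclohexa-1,4-dien-1-yl)-6,10-dimethyl-2-(4-methylpent-3-en-1-yl)dodeca-2,6,10-trienoate
Product: 23 allyl (2E,6E)-9-[(2S)-6-hydroxy-2,7,8-trimethyl-2H-chromen-2-yl]-6-methyl-2-(4-methylpent-3-en-1-yl)nona-2,6-dienoate, via vinyl ortho-quinone methide 22 (not isolated)
Conditions: 3,5-(CF3)2C6H3-squaramide of 9-amino(9-deoxy)epi-quinine or of 9-amino(9-deoxy)epi-quinidine (10 mol %, one pseudo-enantiomer, chosen for the 2S configuration), PhMe (0.05 M), 25 °C, Ar, dark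
Reagents that add atoms: none
Why: Proposed new method: catalytic enantioselective prenylquinone-to-chromenol isomerisation; the squaramide NH pair binds the quinone carbonyl para to the reacting one (the future C6–O), and the quinuclidine, reaching along the unsubstituted C–H edge of the ring (O···C1' about 4.8 Å), removes one enantiotopic C1'–H in the rate-limiting step to give the (Z)-vinyl o-quinone methide 22 as a contact ion pair whose N–H+ sits on one π-face, hydrogen-bonded to the dienone oxygen; the inward-pointing C3' methyl of the E-alkene forces the oxatriene into a helix, so the helix sense is fixed on the catalyst at the moment of deprotonation, and the low-barrier disrotatory oxa-6π closure (O onto the Si face of C3') outruns helix inversion and catalyst release, forming the pyran C–O bond and setting (S)-C2; aromatisation drives the reaction and proton return to the C6 oxygen frees the catalyst; the closest known reaction types are the racemic amine- or pyridine-promoted isomerisation of plastoquinone-type prenylquinones to chromenols, and chiral ion-pair or hydrogen-bond-controlled 6π electrocyclisations and o-quinone methide organocatalysis.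

Step 14
Reactants: 23 allyl (2E,6E)-9-[(2S)-6-hydroxy-2,7,8-trimethyl-2H-chromen-2-yl]-6-methyl-2-(4-methylpent-3-en-1-yl)nona-2,6-dienoate
Product: 24 (2E,6E)-9-[(2S)-6-hydroxy-2,7,8-trimethyl-2H-chromen-2-yl]-6-methyl-2-(4-methylpent-3-en-1-yl)nona-2,6-dienoic acid
Conditions: Pd(PPh3)4 (5 mol %), morpholine (10 equiv), THF, rt, dark; 10 % citric acid work-up
Reagents that add atoms: none
Why: Tsuji–Trost deallylation with excess morpholine as allyl acceptor is neutral and runs at room temperature, so the phenol is not allylated, the enoate geometry holds and C2 is not racemised by ring opening.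

## Compound list
1 | 2,3-dimethylhydroquinone | Cc1c(O)ccc(O)c1C | starting material
2 | 1,4-dimethoxy-2,3-dimethylbenzene | COc1ccc(OC)c(C)c1C | intermediate
3 | 1-bromo-2,5-dimethoxy-3,4-dimethylbenzene | COc1cc(Br)c(OC)c(C)c1C | intermediate
4 | (2E,6E)-farnesol | CC(C)=CCC/C(C)=C/CC/C(C)=C/CO | starting material
5 | (2E,6E)-farnesyl acetate | CC(C)=CCC/C(C)=C/CC/C(C)=C/COC(C)=O | intermediate
6 | (2E,6E)-10-bromo-11-hydroxy-3,7,11-trimethyldodeca-2,6-dien-1-yl acetate, racemic | CC(C)(O)C(Br)CC/C(C)=C/CC/C(C)=C/COC(C)=O | intermediate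
7 | (2E,6E)-10,11-epoxy-3,7,11-trimethyldodeca-2,6-dien-1-yl acetate, racemic, not isolated | CC1(C)OC1CC/C(C)=C/CC/C(C)=C/COC(C)=O | intermediate
8 | (2E,6E)-10,11-epoxy-3,7,11-trimethyldodeca-2,6-dien-1-ol, racemic | CC1(C)OC1CC/C(C)=C/CC/C(C)=C/CO | intermediate
9 | (2E,6E)-3,7,11-trimethyldodeca-2,6-diene-1,10,11-triol, racemic, not isolated | CC(C)(O)C(O)CC/C(C)=C/CC/C(C)=C/CO | intermediate
10 | (4E,8E)-10-hydroxy-4,8-dimethyldeca-4,8-dienal | O=CCC/C(C)=C/CC/C(C)=C/CO | intermediate
11 | 5-bromo-2-methylpent-2-ene | CC(C)=CCCBr | starting material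
12 | 5-iodo-2-methylpent-2-ene | CC(C)=CCCI | intermediate
13 | allyl (triphenyl-λ5-phosphanylidene)acetate | C=CCOC(=O)C=P(c1ccccc1)(c1ccccc1)c1ccccc1 | starting material
14 | [1-(allyloxy)-6-methyl-1-oxohept-5-en-2-yl]triphenylphosphonium iodide, not isolated | C=CCOC(=O)C(CCC=C(C)C)[P+](c1ccccc1)(c1ccccc1)c1ccccc1.[I-] | intermediate
15 | allyl 6-methyl-2-(triphenyl-λ5-phosphanylidene)hept-5-enoate | C=CCOC(=O)C(CCC=C(C)C)=P(c1ccccc1)(c1ccccc1)c1ccccc1 | intermediate
16 | allyl (2E,6E,10E)-12-hydroxy-6,10-dimethyl-2-(4-methylpent-3-en-1-yl)dodeca-2,6,10-trienoate | CC(C)=CCC/C(=C\CC/C(C)=C/CC/C(C)=C/CO)C(=O)OCC=C | intermediate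
17 | allyl (2E,6E,10E)-12-bromo-6,10-dimethyl-2-(4-methylpent-3-en-1-yl)dodeca-2,6,10-trienoate | CC(C)=CCC/C(=C\CC/C(C)=C/CC/C(C)=C/CBr)C(=O)OCC=C | intermediate
18 | (2,5-dimethoxy-3,4-dimethylphenyl)lithium, not isolated | [Li]c1cc(OC)c(C)c(C)c1OC | intermediate
19 | (2,5-dimethoxy-3,4-dimethylphenyl)copper(I), not isolated | [Cu]c1cc(OC)c(C)c(C)c1OC | intermediate
20 | allyl (2E,6E,10E)-12-(2,5-dimethoxy-3,4-dimethylphenyl)-6,10-dimethyl-2-(4-methylpent-3-en-1-yl)dodeca-2,6,10-trienoate | CC(C)=CCC/C(=C\CC/C(C)=C/CC/C(C)=C/Cc1cc(OC)c(C)c(C)c1OC)C(=O)OCC=C | intermediate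
21 | allyl (2E,6E,10E)-12-(4,5-dimethyl-3,6-dioxocyclohexa-1,4-dien-1-yl)-6,10-dimethyl-2-(4-methylpent-3-en-1-yl)dodeca-2,6,10-trienoate | CC(C)=CCC/C(=C\CC/C(C)=C/CC/C(C)=C/CC1=CC(=O)C(C)=C(C)C1=O)C(=O)OCC=C | intermediate
22 | (Z)-vinyl ortho-quinone methide tautomer of 21 (4-hydroxy-2,3-dimethyl-6-alkenylidenecyclohexa-2,4-dien-1-one, side-chain alkenes E), not isolated | CC(C)=CCC/C(=C\CC/C(C)=C/CC/C(C)=C/C=C1/C=C(O)C(C)=C(C)C1=O)C(=O)OCC=C | intermediate
23 | allyl (2E,6E)-9-[(2S)-6-hydroxy-2,7,8-trimethyl-2H-chromen-2-yl]-6-methyl-2-(4-methylpent-3-en-1-yl)nona-2,6-dienoate | CC(C)=CCC/C(=C\CC/C(C)=C/CC[C@@]1(C)C=Cc2cc(O)c(C)c(C)c2O1)C(=O)OCC=C | intermediate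
24 | (2E,6E)-9-[(2S)-6-hydroxy-2,7,8-trimethyl-2H-chromen-2-yl]-6-methyl-2-(4-methylpent-3-en-1-yl)nona-2,6-dienoic acid (CNP0158414.1) | CC(C)=CCC/C(=C\CC/C(C)=C/CC[C@@]1(C)C=Cc2cc(O)c(C)c(C)c2O1)C(=O)O | target

## Counts and risks
Total step count: 14.
Longest linear sequence: 10 steps, from 4 to 24 (steps 3, 4, 5, 6, 9, 10, 11, 12, 13, 14).

**Step 13 (the new reaction).** The risk is low ee, if free 22 closes off the catalyst, or slow turnover.
- The fallback uses known chemistry, sets out from 21 and comes back at 23.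
- Compound 21 is heated in pyridine at reflux in the dark. This is the long-known racemic prenylquinone-to-chromenol isomerisation, and it gives the racemic chromenol allyl ester F1.
- The phenol is acylated with (1S)-(−)-camphanic chloride (Et3N, DMAP, CH2Cl2). This gives the (2S)-chromenyl (1S,4R)-camphanate F2 and the (2R)-chromenyl (1S,4R)-camphanate F3, which are separated by preparative silica HPLC.
- The aryl ester of F2 is cleaved with LiOH (1.2 equiv, THF/H2O, 0 °C). The hindered conjugated allyl ester does not react, and the product is 23.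

**Step 11 (arylcopper allylation).** The risks are SN2' attack, decomposition of bromide 17, and attack of residual aryllithium on the esters.
- The fallback sets out from 16 (together with 1) and comes back at 21. It makes steps 1, 2, 10 and 12 unnecessary.
- Friedel–Crafts allylation of excess 2,3-dimethylhydroquinone 1 with allylic alcohol 16 (BF3·OEt2, dioxane, rt) is the classical prenylquinone method. It gives allyl (2E,6E,10E)-12-(2,5-dihydroxy-3,4-dimethylphenyl)-6,10-dimethyl-2-(4-methylpent-3-en-1-yl)dodeca-2,6,10-trienoate F4.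
- F4 is oxidised with Ag2O (Et2O, MgSO4, rt) to 21.

**Step 8 (alkylation of a stabilised ylide with an unactivated homoallylic iodide).** The risks are a sluggish SN2 reaction and E2 elimination to the diene.
- The fallback sets out from 12 and comes back at 16.
- The far more nucleophilic sodium salt of commercial allyl diethylphosphonoacetate (NaH, THF/DMF, 0 to 50 °C) is alkylated with 12. This gives allyl 2-(diethoxyphosphoryl)-6-methylhept-5-enoate F5.
- Horner–Wadsworth–Emmons reaction of F5 with aldehyde 10 (NaH, THF, 0 °C to rt) gives 16 together with its geometric isomer, allyl (2Z,6E,10E)-12-hydroxy-6,10-dimethyl-2-(4-methylpent-3-en-1-yl)dodeca-2,6,10-trienoate F6. F6 is removed by chromatography.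

## Further compounds
F1 | step 13 | racemic allyl (2E,6E)-9-(6-hydroxy-2,7,8-trimethyl-2H-chromen-2-yl)-6-methyl-2-(4-methylpent-3-en-1-yl)nona-2,6-dienoate | CC(C)=CCC/C(=C\CC/C(C)=C/CCC1(C)C=Cc2cc(O)c(C)c(C)c2O1)C(=O)OCC=C
F2 | step 13 | (2S)-chromen-6-yl (1S,4R)-camphanate of 23 | CC(C)=CCC/C(=C\CC/C(C)=C/CC[C@@]1(C)C=Cc2cc(OC(=O)[C@@]34CC[C@@](C)(C(=O)O3)C4(C)C)c(C)c(C)c2O1)C(=O)OCC=C
F3 | step 13 | (2R)-chromen-6-yl (1S,4R)-camphanate, diastereomer of F2 | CC(C)=CCC/C(=C\CC/C(C)=C/CC[C@]1(C)C=Cc2cc(OC(=O)[C@@]34CC[C@@](C)(C(=O)O3)C4(C)C)c(C)c(C)c2O1)C(=O)OCC=C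
F4 | step 11 | allyl (2E,6E,10E)-12-(2,5-dihydroxy-3,4-dimethylphenyl)-6,10-dimethyl-2-(4-methylpent-3-en-1-yl)dodeca-2,6,10-trienoate | CC(C)=CCC/C(=C\CC/C(C)=C/CC/C(C)=C/Cc1cc(O)c(C)c(C)c1O)C(=O)OCC=C
F5 | step 8 | allyl 2-(diethoxyphosphoryl)-6-methylhept-5-enoate | CCOP(=O)(OCC)C(CCC=C(C)C)C(=O)OCC=C
F6 | step 8 | allyl (2Z,6E,10E)-12-hydroxy-6,10-dimethyl-2-(4-methylpent-3-en-1-yl)dodeca-2,6,10-trienoate | CC(C)=CCC/C(=C/CC/C(C)=C/CC/C(C)=C/CO)C(=O)OCC=C
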